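Whenever I take a reading from this flask, the protic impurity left tells me where product and crystals together stand, without a look at the clock.

    starting material + dissolved gas + catalyst → catalyst + product (k1 = 270 M⁻² h⁻¹)
    crystals ⇌ product, rate k2*(cs2 - [product]) while solid is left; crystals form when [product] > cs2 (cs2 = 0.23 M, k2 = 0.59 h⁻¹)
    starting material + protic impurity → quenched substrate (k3 = 0.27 M⁻¹ h⁻¹)
    dissolved gas + catalyst ⇌ idle complex, settled at all times (K4 = 40 M⁻¹)
    gas phase ⇌ dissolved gas, rate k5*(csat - [dissolved gas]) (k5 = 1.8 h⁻¹, csat = 200 mM)

starting material 0.80 M; gas phase 200 mM (held); protic impurity 0.240 M; catalyst 1 mol%; time 20 h

1. product and crystals together at 20 h, in percent of the starting material charged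
2. the change that raises the amount of product and crystals together at 20 h, in percent of the starting material charged most ("none" if none brings more than 2 percentage points) (south-east / north-west / north-east / south-west / none)
3. amount of product and crystals together at 20 h, in percent of the starting material charged, after south-east

In this flask two pseudo-first-order rates compete for the starting material: the catalysed step at 0.0480 h⁻¹ and the quench at 0.0648 h⁻¹ with the impurity as charged, a ratio of 0.741. The first figure takes the gas at saturation, where the idle complex holds 88.9% of the catalyst. I may take it so because the transfer can carry 0.450 h⁻¹ in fractions of the charge, far more than the 0.0480 h⁻¹ the catalysed step uses.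

With the gas held at saturation, dividing one rate by the other removes starting material and time, and integrating gives the fraction made as a constant times ln(impurity charged / impurity left). That constant, 0.222, is my yield per e-fold, a selectivity factor in fractions of the charge: the fraction made while the impurity left falls by a factor e.

Doubling the catalyst doubles it to 0.444. Doubling the saturation concentration multiplies it by 1.06. Crystals are counted in, so doubling the dissolution coefficient moves nothing. I choose south-east.

If starting material averages 0.5 of the charge over 20 h, I reckon 48.0%, with 11.5% of the impurity left. For south-east that average changes, so I commit to no number.

The forecast gives 48%, south-east and 67% after it, on the ground that “most of the catalyst sits as the idle complex”.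

The simulated flask gives 47.7%; south-east gains 19 percentage points and reaches 67.0%. At 20.0 h this flask holds 11.1% of its impurity, and the yield per e-fold turns that reading into 48.8%. In the neighbouring flask with 0.25 mol% of catalyst, the yield per e-fold scales to 0.0556. Its 5.0% of impurity left then turns into 16.7%, and that flask stands at 16.4%.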